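The earlier runs and the new flask come from a simulation for an exercise, noise included.

If a protic impurity consumes partner, the partner charged overstates the target to expect. Four flasks are to be judged from three earlier runs.

the same everywhere: starting material 21 mM

|  | partner | protic impurity | temperature | remark | time |
|---|---|---|---|---|---|
| green | 21 mM | 6.3 mM | 0 °C | run made earlier |  |
| red | 32 mM | 6.3 mM | 35 °C | run made earlier |  |
| violet | 14.7 mM | 9.4 mM | 0 °C | run made earlier |  |
| Friday's | 14.7 mM | 6.30 mM | 35 °C |  | 25 min |
| Wednesday's | 14.7 mM | 6.30 mM | 5 °C |  | 25 min |
| Thursday's | 14.7 mM | 6.30 mM | 65 °C |  | 25 min |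
| Tuesday's | 14.7 mM | 6.30 mM |  | at 65 °C until 5.0 min, from then on at 5 °C | 25 min |

| run | time / min | open intermediate / % | target / % |
|---|---|---|---|
| green | 30.0 | 27.6 | 57.3 |
| green | 60.0 | 20.4 | 67.4 |
| green | 80.0 | 18.4 | 68.2 |
| green | 120 | 14.7 | 69.6 |
| green | 150 | 14.6 | 70.2 |
| green | 180 | 13.4 | 70.2 |
| red | 2.00 | 8.5 | 81.2 |
| red | 6.00 | 0.7 | 92.0 |
| red | 10.0 | 0 | 92.8 |
| red | 15.0 | 0 | 93.4 |
| red | 25.0 | 0 | 94.3 |
| red | 30.0 | 0 | 93.4 |
| violet | 30.0 | 47.8 | 28.8 |
| violet | 60.0 | 40.4 | 33.3 |
| violet | 120 | 30.3 | 32.7 |
| violet | 150 | 29.7 | 30.9 |
| violet | 180 | 25.6 | 33.2 |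

(each reading ± 1 percentage point)

- the numbers in the tables scatter by 1 percentage point (one standard deviation)
- a reading or a percentage of target counts all its forms, free or not

- which flask leads in amount of open intermediate, in percent of the starting material charged ("all alike" within 1.5 percentage points) (Friday's / Wednesday's / Thursday's / Tuesday's / all alike)
- how much open intermediate is there at the end, in percent of the starting material charged: Friday's
- how much open intermediate is there at the end, in percent of the starting material charged: Wednesday's
- how much open intermediate is there at the end, in percent of the starting material charged: Thursday's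
- how much open intermediate is there at the end, in percent of the starting material charged: Tuesday's

The green run holds a puzzle. Its target reads 70.2% at 150 min and 70.2% at 180 min, so it has stopped, yet 13.4% of open intermediate still stands beside it. Open intermediate is present, but it no longer yields target, so something else must be missing.

Suppose the protic impurity takes partner first, and reckon with what it leaves. The free-partner share is the partner left after the impurity has taken its whole charge, divided by the starting material charged: (c partner − c protic impurity)/c starting material. In the new flasks it is 40.0%. In green it is 70.0%, close to where green's target stops, so free partner acts there as the limiting reagent. In violet it is 25.2%, and violet's target reads 33.2%, more than that share. Some partner therefore escapes the impurity in violet.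

Wednesday's flask is cold, like violet, and has the same partner charge. Violet at 30.0 min reads open intermediate as 0.671 of everything that is not target. My own reckoning lends this ratio to Wednesday's flask and applies it to the 60.0% beyond the free-partner share, which gives 40.3% of open intermediate. This reckoning holds no temperature term, so it is told for Wednesday's flask and ranks none of the four.

The forecast names Wednesday's as leader, with 36% there because “closure is unfinished”, and 15%, 4% and 8% for Friday's, Thursday's and Tuesday's.

Wednesday's flask leads with 37.9%, against 8.98% in Friday's, 1.30% in Thursday's and 3.64% in Tuesday's.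

    open intermediate + second intermediate → target (k = 0.174 L mol⁻¹ s⁻¹, Ea = 50.0 kJ mol⁻¹)
    starting material ⇌ open intermediate (K = 5.00, k = 0.00925 s⁻¹, Ea = 74.0 kJ mol⁻¹, ΔH = 7.00 kJ mol⁻¹)
    partner → second intermediate (k = 0.00719 s⁻¹, Ea = 77.0 kJ mol⁻¹)
    2 open intermediate → homo product (k = 0.00851 L mol⁻¹ s⁻¹, Ea = 63.0 kJ mol⁻¹)
    partner + protic impurity → quenched reagent (k = 1.34 L mol⁻¹ s⁻¹, Ea = 40.0 kJ mol⁻¹)
    crystals ⇌ target, rate k6*(cs6 - [target]) while solid is left; crystals form when [target] > cs6 (solubility = 4.50 mM, k = 0.0567 s⁻¹)
    (constants at 5 °C)

Wednesday's target stands at 41.3%, near the free-partner share of 40.0%, with 17.1% of the impurity's own charge left. One more flask like Tuesday's, charged with 8.4 mM of starting material, has a free-partner share of >99.9%. It ends with 91.8% of target and 0% of open intermediate.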